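## The problem

Target 30, (15S)-16-acetoxycarnosol, is an abietane in which C20, carried by the quaternary C10, is lactonised onto the benzylic oxygen at C7. Ring B and the lactone thus form a benzo-fused 2-oxabicyclo[2.2.2]octan-3-one (bridgeheads C10 and C7; bridges C20(=O)–O, C5–C6 and the arene bond C8–C9), with ring A (C1–C5 and C10, C4 being CMe2) trans-fused across C5–C10. The three cage stereocentres are tied together: the bridge forces C7–O and C10–C20 to be cis, so only the orientation of C5–H relative to C20 is a free choice. The fourth stereocentre, C15, lies on the ring C side chain beyond the flat arene; it can neither be set from the cage nor steer it, so it has to be made on its own, and the sense of the cage relative to it has to be controlled separately or settled by separation. Ring C is pentasubstituted, and once C9 and C13 are occupied both C8 and C14 are para to a methoxy group, so the carbon on C8 cannot be left to ordinary electrophilic substitution. The groups that limit the choice of reagents are the air-sensitive catechol, the primary acetate on O16 (lost to organolithiums, amide bases and hydroxide) and the terminal alkene of the chain, which forbids oxidative cleavage or benzylic oxidation once it is in place. The key step is possible because the lactone-bridged ring B is the formal [4+2] adduct of the C5=C6 alkene and a 2-benzopyran-3-one whose diene termini are C10 and C7. An o-formylarylacetic acid carrying the C1–C6 chain on C10 therefore already holds every atom of rings A and B and of the lactone.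

## Retrosynthesis

**Unmasking (30 from 29).** No skeletal bond is cut; only the two aryl O–CH3 bonds go. Methyl ethers are preferred to benzyl ethers (hydrogenolysis would threaten the benzylic C7–O bond) and to acetal-type groups (they would not survive the acidic steps). The C11 methoxy group also directs the lithiation at C9. The forward reaction, a Lewis-acid ether cleavage on 29, must spare the primary acetate and the lactone.

**Key disconnection (29 from 28, and 28 from 26 through 27).** C10–C5 and C7–C6 are cut together. This removes rings A and B and three stereocentres at once and keeps the lactone as the third bridge of the diene. Cutting only one of the two bonds would leave the quaternary C10 and the bridge as separate problems. The pyranone 28 is the dehydration product of the formyl acid 26, reached through the lactol acetate 27, and the same acylating medium places the acetate on O16. Hence 26 is monocyclic with C15 as its only relevant stereocentre. The forward reaction must hold the tether exo to give the trans A/B fusion. It cannot be asked to choose the diene face, so a separation of 29 from the adduct of the other face is part of the plan.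

**C10–C1 (26 from 25, 23, and 23 from 16 + 21).** The chain is attached by alkylating the enolate 22 of the arylacetate 16 with the primary iodide 21. The neighbouring cut, C9–C10 by enolate arylation, would need a doubly ortho-substituted aryl halide and is less reliable. This cut divides the molecule into an aromatic half and a six-carbon chain. The forward reaction needs the aldehyde masked as an acetal, the acid as an ester and O16 as a silyl ether, so that C10–H is the only acidic site.

**C8–C7 (16 from 15, 13 and 12).** The formyl carbon is cut from the arene. It is introduced as the acrylate of 13 by carboxylate-directed C–H olefination of the arylacetic acid 12, followed by cleavage of the alkene to 15. The neighbouring options are weaker. An electrophilic hydroxymethylation with lactonisation would have to choose between C8 and C14. It would also deliver C7 at the alcohol level, so that a later benzylic oxidation would have to compete with C10–H and C15–H and spare the alkene. The directed palladation can only reach C8, and C7 arrives as the aldehyde before the alkene exists.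

**C9–C10 (12 from 10, and 10 from 8 through 9).** The aryl–CH2 bond is cut to the aryllithium 9, obtained by methoxy-directed lithiation of 8 at the only position next to a methoxy group, and a two-carbon electrophile. Oxidation of the alcohol 10 then gives the acid. Allylation followed by oxidative cleavage was set aside because it would expose the electron-rich ring to strong oxidants. The precursor 8 has no substituent at C8 or C9.

**C15–CH3 (8 from 7, 6, 4, and 4 from 1 + 2).** The methyl group is cut from C15. The arylacetic acid 1 is commercial, and its imide 4 with the auxiliary 2 is methylated under auxiliary control to 6. Reduction to 7 and silylation to 8 follow. Setting C15 first places the only epimerisable stage (the imide 6) at the start, after which C15 is a non-acidic benzylic centre.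

**Chain (21 from 20, 18 and 17).** The iodide 21 comes from the alcohol 20. This is the product of hydroborating the less hindered alkene of the diene 18, itself the methylenation product of the commercial aldehyde 17. The forward sequence needs only discrimination between an open vinyl group and one on a quaternary carbon.

## Roads not taken

Alternative 1: ring contraction of an isochromanone by Ireland–Claisen rearrangement. The cut is C10–C5, paid for in the forward direction by breaking O–C7. The lactone A2, with a 3,3-dimethylpenta-1,4-dienyl group on C7 and an allyl group on C10, is converted into its silyl ketene acetal (C10=C20). The [3,3] shift then forms C10–C5 and gives the dihydronaphthalene acid A1 with a C6=C7 styrene.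
- **Merits:** the one carbinol stereocentre at C7 of A2 is relayed to C5 and C10, so the absolute configuration of the carbocyclic core is controlled. The chosen plan cannot do this, and on that point this road is better.
- **Weak points:** the rearrangement destroys the lactone bridge the target needs, so C7–O must be rebuilt on the styrene of A1 with the right facial sense. Ring A is still open and needs ring-closing metathesis of the allyl and vinyl groups and a hydrogenation that must leave or later reinstall the correct C5–C10 relationship. The shift has to pass through a boat-like transition state inside a six-membered lactone while joining the quaternary C10 to a carbon next to the quaternary C4.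
- **Comparison:** the chosen plan accepts that about half of the pyranone 28 is lost to the other diene face. In return the cycloaddition closes both rings and the bridge in one operation, with a single deprotection after it, against at least four further operations on a crowded core here.

Alternative 2: aryne Diels–Alder onto a ring A silyloxydiene. The cuts are C7–C8 and C9–C10. The aryne (C8≡C9), released from the iodoaryl triflate A4 by halogen–metal exchange with an alkyllithium, adds across the termini C7 and C10 of the bicyclic silyloxydiene A5 and gives the benzobicyclo[2.2.2]octadiene A3.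
- **Merits:** the route is highly convergent, and the C5 stereocentre of A5 with the adjacent CMe2 group shields one diene face, so C7 and C10 follow from C5. In convergence and face control this road is better than the chosen one.
- **Weak points:** the bridge that forms is a two-carbon silyl enol ether and not the C20(=O)–O lactone. Oxidative cleavage leaves C10 with the right one-carbon unit but C7 with a carbon that must be exchanged for oxygen with retention, which means several steps on the finished cage. The orientation of the unsymmetrical aryne is favoured electronically (the nucleophilic diene terminus C7 goes to C8, remote from the methoxy group) but opposed sterically, because the fully substituted C10 must bond to C9 next to that methoxy group. Making A4 also requires placing a leaving group selectively at C8, the same regiochemical problem the chosen route solves by directed palladation.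
- **Comparison:** the chosen plan sets against this that the lactone arrives complete in 29 and no skeletal surgery follows the cycloaddition.

Alternative 3: asymmetric Robinson annulation on a 2-tetralone carboxylate. The cuts are C10–C1 and C4=C5. The β-keto ester A7 adds through C10 to but-3-en-2-one A8 under a chiral amine–thiourea catalyst, and aldol condensation closes ring A to give the enone ester A6.
- **Merits:** the quaternary C10 is set catalytically and enantioselectively by a well-established reaction type, C20 is at the ester level from the start and the reagents are cheap. In absolute control of C10 this road is better than the chosen one.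
- **Weak points:** only one of the three cage stereocentres is made. There remain the double methylation at C4, removal of the C3 ketone, reduction of the ring-fusion alkene to the trans A/B junction (uncertain with an axial C20 ester on the β face) and benzylic oxygenation at C7 on the β face with lactonisation. That is a long endgame in which C5 and C7 are each a separate stereochemical problem.
- **Comparison:** the chosen plan sets against it that C5, C7 and C10 are fixed relative to one another in the single step from 28 to 29, with the bridge in place.

Key step: step 16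

Remark: skeleton atoms carry abietane numbers (lactone carbon C20, side chain C15–C17 with O16 on C16). By CIP analysis the target is 5S,7S,10R,15S. The formyl acids 15, 25 and 26 are drawn open-chain although they equilibrate with their lactols.

## Route

Step 1
Reactants: 1 2,3-dimethoxyphenylacetic acid; 2 (S)-4-benzyloxazolidin-2-one
Product: 4 (4S)-4-benzyl-3-[2-(2,3-dimethoxyphenyl)acetyl]oxazolidin-2-one, via mixed pivalic anhydride 3 (not isolated)
Conditions: t-BuCOCl, Et3N, THF, −20 °C; then 2, LiCl, rt
Reagents that add atoms: none
Why: N-acylation of the oxazolidinone through the mixed anhydride under LiCl/Et3N activation, a standard way to attach an arylacetic acid to an Evans auxiliary; no stereocentre is at stake.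

Step 2
Reactants: 4
Product: 6 (4S)-4-benzyl-3-[(2S)-2-(2,3-dimethoxyphenyl)propanoyl]oxazolidin-2-one, via sodium enolate 5 (not isolated)
Conditions: NaN(SiMe3)2, THF, −78 °C; then MeI, −78 → −40 °C; AcOH quench
Reagents that add atoms: iodomethane, `CI`
Why: Evans asymmetric alkylation: the chelated sodium Z-enolate 5 is methylated on the face opposite the benzyl group of the (4S)-auxiliary, which sets C15 as S; the cold acidic quench avoids epimerising the acidic benzylic C–H.

Step 3
Reactants: 6
Product: 7 (2S)-2-(2,3-dimethoxyphenyl)propan-1-ol
Conditions: LiBH4, H2O (1 equiv), Et2O, 0 °C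
Reagents that add atoms: none
Why: Reductive cleavage of the N-acyloxazolidinone gives the primary alcohol and returns the auxiliary; hydride attack at the exocyclic carbonyl does not enolise C15, so the S configuration is kept.

Step 4
Reactants: 7
Product: 8 {[(2S)-2-(2,3-dimethoxyphenyl)propyl]oxy}triisopropylsilane
Conditions: i-Pr3SiCl, imidazole, DMF, rt
Reagents that add atoms: chlorotriisopropylsilane, `CC(C)[Si](Cl)(C(C)C)C(C)C`
Why: Silyl ether formation on a primary alcohol; the triisopropylsilyl group tolerates alkyllithiums, amide bases, hydroxide and mild acid and is removed by fluoride.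

Step 5
Reactants: 8
Product: 10 2-{2,3-dimethoxy-4-[(2S)-1-(triisopropylsilyloxy)propan-2-yl]phenyl}ethanol, via aryllithium 9 (not isolated)
Conditions: n-BuLi, TMEDA, Et2O, 0 °C → rt; then ethylene oxide, −78 °C → rt; H2O
Reagents that add atoms: ethylene oxide, `C1CO1`
Why: Directed ortho-metalation: C9 is the only ring position next to a methoxy group, so lithiation occurs there, and the aryllithium opens the epoxide to make the C9–C10 bond with C20 at the alcohol level.

Step 6
Reactants: 10
Product: 12 2-{2,3-dimethoxy-4-[(2S)-1-(triisopropylsilyloxy)propan-2-yl]phenyl}acetic acid, via arylacetaldehyde 11 (not isolated)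
Conditions: TEMPO (cat.), NaClO2, NaOCl (cat.), MeCN/phosphate buffer (pH 6.7), 35 °C
Reagents that add atoms: sodium chlorite, `[Na+].[O-]Cl=O`
Why: TEMPO-catalysed oxidation with NaClO2 as terminal oxidant takes the primary alcohol through the aldehyde to the acid at buffered pH, without chlorinating the electron-rich ring or touching the silyl ether.

Step 7
Reactants: 12
Product: 13 2-{6-[(1E)-3-ethoxy-3-oxoprop-1-en-1-yl]-2,3-dimethoxy-4-[(2S)-1-(triisopropylsilyloxy)propan-2-yl]phenyl}acetic acid
Conditions: Pd(OAc)2 (5 mol %), Ac-Ile-OH (10 mol %), KHCO3, ethyl acrylate, O2 (1 atm), t-AmylOH, 90 °C; then 1 M HCl (work-up)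
Reagents that add atoms: ethyl acrylate, `C=CC(=O)OCC`
Why: Carboxylate-directed ortho C–H olefination (oxidative Heck reaction) by divalent palladium with a mono-N-protected amino acid ligand, a reaction established for phenylacetic acids; the six-membered palladacycle can form only at C8 because the other ortho position carries the C11 methoxy group, so C8–C7 is made with no competition from C14.

Step 8
Reactants: 13
Product: 15 2-{6-formyl-2,3-dimethoxy-4-[(2S)-1-(triisopropylsilyloxy)propan-2-yl]phenyl}acetic acid, via diol 14 (not isolated)
Conditions: OsO4 (2 mol %), NaIO4, 2,6-lutidine, dioxane/H2O, rt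
Reagents that add atoms: osmium tetroxide, `O=[Os](=O)(=O)=O`; sodium periodate, `[Na+].[O-]I(=O)(=O)=O`
Why: Lemieux–Johnson cleavage: catalytic OsO4 dihydroxylates the only alkene and NaIO4 cleaves the diol, so C7 arrives directly as the aldehyde before the chain alkene is present.

Step 9
Reactants: 15
Product: 16 methyl 2-{6-(dimethoxymethyl)-2,3-dimethoxy-4-[(2S)-1-(triisopropylsilyloxy)propan-2-yl]phenyl}acetate
Conditions: HC(OMe)3, MeOH, TsOH (cat.), rt → 40 °C
Reagents that add atoms: trimethyl orthoformate, `COC(OC)OC`; methanol, `CO`
Why: Acid-catalysed acetalisation combined with Fischer esterification, driven by the orthoformate as water scavenger; aldehyde and acid are masked in one operation so that only C10–H stays acidic, and the mild acid leaves the silyl ether in place.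

Step 10
Reactants: 17 2,2-dimethylpent-4-enal
Product: 18 3,3-dimethylhexa-1,5-diene
Conditions: Ph3PCH3Br, KOtBu, THF, 0 °C → rt; pentane/H2O work-up, distillation
Reagents that add atoms: methyltriphenylphosphonium bromide, `C[P+](c1ccccc1)(c1ccccc1)c1ccccc1.[Br-]`
Why: Wittig methylenation of a non-enolisable α-quaternary aldehyde; the volatile diene is taken into pentane and distilled.

Step 11
Reactants: 18
Product: 20 4,4-dimethylhex-5-en-1-ol, via alkyldisiamylborane 19 (not isolated)
Conditions: (Me2CHCHMe)2BH (1 equiv, from BH3·THF and 2-methylbut-2-ene), THF, 0 °C; then NaOH, H2O2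
Reagents that add atoms: hydrogen peroxide, `OO`
Why: Hydroboration–oxidation with a hindered dialkylborane: disiamylborane adds to the open allylic vinyl group much faster than to the vinyl group on the quaternary carbon and places boron on the terminal carbon, so one equivalent gives the anti-Markovnikov alcohol of one alkene only.

Step 12
Reactants: 20
Product: 21 6-iodo-3,3-dimethylhex-1-ene
Conditions: I2, PPh3, imidazole, CH2Cl2, 0 °C → rt
Reagents that add atoms: iodine, `II`
Why: Appel-type iodination of a primary alcohol under neutral conditions gives the unhindered primary iodide needed as the alkylating agent.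

Step 13
Reactants: 16 methyl 2-{6-(dimethoxymethyl)-2,3-dimethoxy-4-[(2S)-1-(triisopropylsilyloxy)propan-2-yl]phenyl}acetate; 21 6-iodo-3,3-dimethylhex-1-ene
Product: 23 methyl 2-{6-(dimethoxymethyl)-2,3-dimethoxy-4-[(2S)-1-(triisopropylsilyloxy)propan-2-yl]phenyl}-6,6-dimethyloct-7-enoate (both C10 epimers), via lithium enolate 22 (not isolated)
Conditions: LiN(i-Pr)2, THF, −78 °C; then 21, DMPU, −78 → 0 °C
Reagents that add atoms: none
Why: Ester enolate alkylation: the amide base removes the only acidic proton (C10–H) and the enolate is alkylated by the primary iodide to form C10–C1; the two ortho substituents suppress dialkylation, and the C10 configuration is irrelevant because C10 becomes trigonal in step 16.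

Step 14
Reactants: 23
Product: 25 2-{6-formyl-2,3-dimethoxy-4-[(2S)-1-(triisopropylsilyloxy)propan-2-yl]phenyl}-6,6-dimethyloct-7-enoic acid (both C10 epimers), via lithium carboxylate 24 (not isolated)
Conditions: LiOH, THF/MeOH/H2O, 60 °C; then 1 M HCl (pH 2), THF/H2O, rt
Reagents that add atoms: lithium hydroxide, `[Li+].[OH-]`; water, `O`
Why: Saponification of the methyl ester, then acid hydrolysis of the aryl dimethyl acetal on acidification; the terminal alkene is inert to both stages, the silyl ether should largely survive the brief dilute acid, and any loss of it only anticipates step 15.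

Step 15
Reactants: 25
Product: 26 2-{6-formyl-4-[(2S)-1-hydroxypropan-2-yl]-2,3-dimethoxyphenyl}-6,6-dimethyloct-7-enoic acid (both C10 epimers)
Conditions: HF·pyridine, pyridine, THF, 0 °C → rt
Reagents that add atoms: none
Why: Fluoride-mediated silyl ether cleavage under buffered conditions that tolerate the free acid and aldehyde; the product is used crude because hydroxyl, formyl and carboxyl groups in one molecule invite oligomerisation on storage.

Step 16
Reactants: 26
Product: 29 (5S,7S,10R,15S)-16-acetoxy-11,12-dimethoxyabieta-8,11,13-trien-20,7-olide, via lactol acetate 27 (not isolated), via 2-benzopyran-3-one 28 (not isolated)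
Conditions: Ac2O, pyridine, DMAP (cat.), rt; then PhMe (0.01 M), 110 °C; SiO2 chromatography
Reagents that add atoms: acetic anhydride, `CC(=O)OC(C)=O`
Why: Acetic anhydride acetylates O16 and the lactol hydroxyl to give 27, and loss of acetic acid across C7 and C10 on heating gives the o-quinoid pyranone 28, a locked s-cis diene with termini C10 and C7. A concerted, suprafacial intramolecular Diels–Alder addition to the unactivated C5=C6 alkene then forms C10–C5 and C7–C6 and restores the aromatic ring; the closest known reaction type is the intramolecular cycloaddition of 2-benzopyran-3-ones generated in this way from o-acylarylacetic acids, which gives bridged lactones. Ring A closes as a six-membered carbocycle in the fused (type 1) mode through the four-carbon tether C1–C4, and ring B closes as the six-membered ring C5–C10 whose C5–C6 unit becomes the third bridge of the benzo-fused 2-oxabicyclo[2.2.2]octanone. C7 and C10 are set together by the lactone bridge, which is carried through intact, so C7–O and C10–C20 are necessarily cis. C5 is set relative to C10 by the exo orientation of the tether, in which C4 lies on the lactone side and its methyl groups avoid the arene and the C11 methoxy group, giving the trans A/B fusion. Regioselectivity is fixed by the tether and chemoselectivity by the absence of any other alkene, while high dilution suppresses dimerisation of 28. The substrate cannot secure the diene face, because C15 is too far from C10 and C7 to bias it. Hence 29 is expected together with a similar amount of its (5R,7R,10S,15S) diastereomer, each as a single enantiomer because C15 is fixed, and 29 is isolated by chromatography.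

Step 17
Reactants: 29
Product: 30 (5S,7S,10R,15S)-16-acetoxy-11,12-dihydroxyabieta-8,11,13-trien-20,7-olide
Conditions: BBr3, CH2Cl2, −78 → −20 °C; then MeOH, aq NaHCO3, under Ar
Reagents that add atoms: none
Why: Lewis-acid cleavage of aryl methyl ethers: the two adjacent methoxy groups are removed through a cyclic catechol borate that is hydrolysed on work-up; the primary acetate and the bridgehead benzylic lactone, which cannot ionise to a planar cation, should survive at or below −20 °C, and the catechol is handled under argon.

## Compound list

```
1 | 2,3-dimethoxyphenylacetic acid | COc1cccc(CC(=O)O)c1OC | starting material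
2 | (S)-4-benzyloxazolidin-2-one | O=C1N[C@@H](Cc2ccccc2)CO1 | starting material
3 | 2-(2,3-dimethoxyphenyl)acetic pivalic anhydride (formed in situ) | CC(C)(C)C(=O)OC(=O)Cc1cccc(OC)c1OC | intermediate
4 | (4S)-4-benzyl-3-[2-(2,3-dimethoxyphenyl)acetyl]oxazolidin-2-one | O=C(Cc1cccc(OC)c1OC)N1[C@@H](Cc2ccccc2)COC1=O | intermediate
5 | sodium (Z)-enolate of 4 (formed in situ) | [Na+].[O-]/C(=C\c1cccc(OC)c1OC)N1[C@@H](Cc2ccccc2)COC1=O | intermediate
6 | (4S)-4-benzyl-3-[(2S)-2-(2,3-dimethoxyphenyl)propanoyl]oxazolidin-2-one | O=C([C@@H](C)c1cccc(OC)c1OC)N1[C@@H](Cc2ccccc2)COC1=O | intermediate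
7 | (2S)-2-(2,3-dimethoxyphenyl)propan-1-ol | OC[C@@H](C)c1cccc(OC)c1OC | intermediate
8 | {[(2S)-2-(2,3-dimethoxyphenyl)propyl]oxy}triisopropylsilane | CC(C)[Si](OC[C@@H](C)c1cccc(OC)c1OC)(C(C)C)C(C)C | intermediate
9 | {2,3-dimethoxy-4-[(2S)-1-(triisopropylsilyloxy)propan-2-yl]phenyl}lithium (formed in situ) | CC(C)[Si](OC[C@@H](C)c1ccc([Li])c(OC)c1OC)(C(C)C)C(C)C | intermediate
10 | 2-{2,3-dimethoxy-4-[(2S)-1-(triisopropylsilyloxy)propan-2-yl]phenyl}ethanol | CC(C)[Si](OC[C@@H](C)c1ccc(CCO)c(OC)c1OC)(C(C)C)C(C)C | intermediate
11 | 2-{2,3-dimethoxy-4-[(2S)-1-(triisopropylsilyloxy)propan-2-yl]phenyl}acetaldehyde (formed in situ) | CC(C)[Si](OC[C@@H](C)c1ccc(CC=O)c(OC)c1OC)(C(C)C)C(C)C | intermediate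
12 | 2-{2,3-dimethoxy-4-[(2S)-1-(triisopropylsilyloxy)propan-2-yl]phenyl}acetic acid | CC(C)[Si](OC[C@@H](C)c1ccc(CC(=O)O)c(OC)c1OC)(C(C)C)C(C)C | intermediate
13 | 2-{6-[(1E)-3-ethoxy-3-oxoprop-1-en-1-yl]-2,3-dimethoxy-4-[(2S)-1-(triisopropylsilyloxy)propan-2-yl]phenyl}acetic acid | CCOC(=O)/C=C/c1cc([C@H](C)CO[Si](C(C)C)(C(C)C)C(C)C)c(OC)c(OC)c1CC(=O)O | intermediate
14 | 2-{6-(3-ethoxy-1,2-dihydroxy-3-oxopropyl)-2,3-dimethoxy-4-[(2S)-1-(triisopropylsilyloxy)propan-2-yl]phenyl}acetic acid (syn diol, both enantiomeric diol faces, formed in situ) | CCOC(=O)C(O)C(O)c1cc([C@H](C)CO[Si](C(C)C)(C(C)C)C(C)C)c(OC)c(OC)c1CC(=O)O | intermediate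
15 | 2-{6-formyl-2,3-dimethoxy-4-[(2S)-1-(triisopropylsilyloxy)propan-2-yl]phenyl}acetic acid | O=Cc1cc([C@H](C)CO[Si](C(C)C)(C(C)C)C(C)C)c(OC)c(OC)c1CC(=O)O | intermediate
16 | methyl 2-{6-(dimethoxymethyl)-2,3-dimethoxy-4-[(2S)-1-(triisopropylsilyloxy)propan-2-yl]phenyl}acetate | COC(=O)Cc1c(C(OC)OC)cc([C@H](C)CO[Si](C(C)C)(C(C)C)C(C)C)c(OC)c1OC | intermediate
17 | 2,2-dimethylpent-4-enal | C=CCC(C)(C)C=O | starting material
18 | 3,3-dimethylhexa-1,5-diene | C=CCC(C)(C)C=C | intermediate
19 | (4,4-dimethylhex-5-en-1-yl)bis(3-methylbutan-2-yl)borane (formed in situ) | C=CC(C)(C)CCCB(C(C)C(C)C)C(C)C(C)C | intermediate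
20 | 4,4-dimethylhex-5-en-1-ol | C=CC(C)(C)CCCO | intermediate
21 | 6-iodo-3,3-dimethylhex-1-ene | C=CC(C)(C)CCCI | intermediate
22 | lithium enolate of 16 (formed in situ) | [Li+].COC([O-])=Cc1c(C(OC)OC)cc([C@H](C)CO[Si](C(C)C)(C(C)C)C(C)C)c(OC)c1OC | intermediate
23 | methyl 2-{6-(dimethoxymethyl)-2,3-dimethoxy-4-[(2S)-1-(triisopropylsilyloxy)propan-2-yl]phenyl}-6,6-dimethyloct-7-enoate (both C10 epimers) | COC(=O)C(CCCC(C)(C)C=C)c1c(C(OC)OC)cc([C@H](C)CO[Si](C(C)C)(C(C)C)C(C)C)c(OC)c1OC | intermediate
24 | lithium 2-{6-(dimethoxymethyl)-2,3-dimethoxy-4-[(2S)-1-(triisopropylsilyloxy)propan-2-yl]phenyl}-6,6-dimethyloct-7-enoate (formed in situ) | [Li+].[O-]C(=O)C(CCCC(C)(C)C=C)c1c(C(OC)OC)cc([C@H](C)CO[Si](C(C)C)(C(C)C)C(C)C)c(OC)c1OC | intermediate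
25 | 2-{6-formyl-2,3-dimethoxy-4-[(2S)-1-(triisopropylsilyloxy)propan-2-yl]phenyl}-6,6-dimethyloct-7-enoic acid (both C10 epimers) | O=Cc1cc([C@H](C)CO[Si](C(C)C)(C(C)C)C(C)C)c(OC)c(OC)c1C(CCCC(C)(C)C=C)C(=O)O | intermediate
26 | 2-{6-formyl-4-[(2S)-1-hydroxypropan-2-yl]-2,3-dimethoxyphenyl}-6,6-dimethyloct-7-enoic acid (both C10 epimers) | O=Cc1cc([C@H](C)CO)c(OC)c(OC)c1C(CCCC(C)(C)C=C)C(=O)O | intermediate
27 | (2S)-2-[1-acetoxy-4-(4,4-dimethylhex-5-en-1-yl)-5,6-dimethoxy-3-oxoisochroman-7-yl]propyl acetate (lactol acetate, formed in situ) | CC(=O)OC[C@@H](C)c1cc2C(OC(C)=O)OC(=O)C(CCCC(C)(C)C=C)c2c(OC)c1OC | intermediate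
28 | (2S)-2-[4-(4,4-dimethylhex-5-en-1-yl)-5,6-dimethoxy-3-oxo-3H-2-benzopyran-7-yl]propyl acetate (2-benzopyran-3-one, formed in situ) | CC(=O)OC[C@@H](C)C1=CC2=COC(=O)C(CCCC(C)(C)C=C)=C2C(OC)=C1OC | intermediate
29 | (5S,7S,10R,15S)-16-acetoxy-11,12-dimethoxyabieta-8,11,13-trien-20,7-olide (16-acetoxycarnosol dimethyl ether) | CC(=O)OC[C@@H](C)c1cc2c(c(OC)c1OC)[C@@]13CCCC(C)(C)[C@@H]1C[C@@H]2OC3=O | intermediate
30 | (5S,7S,10R,15S)-16-acetoxy-11,12-dihydroxyabieta-8,11,13-trien-20,7-olide, (15S)-16-acetoxycarnosol, CNP0105472.1 | CC(=O)OC[C@@H](C)c1cc2c(c(O)c1O)[C@@]13CCCC(C)(C)[C@@H]1C[C@@H]2OC3=O | target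
```

## Step count and least certain steps

Total: 17 steps. Longest linear sequence: 14 steps (steps 1–9 and 13–17); the iodide 21 comes from a three-step branch (steps 10–12).

**Step 16 (key step).** Three things may go wrong.
- There is no facial discrimination, since nothing in 28 tells the alkene which diene face to take. About half the material is therefore expected to end up in the (5R,7R,10S,15S) series, and the route depends on separating two adducts that differ only in the relation between remote stereo elements.
- The pyranone may dimerise if addition to the vinyl group on the quaternary carbon is slow.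
- Some material may leak through the endo tether orientation to the cis-fused series.

Fallback (sets out from 25, returns at 29): the acetylation is uncoupled from the cycloaddition and the separation is moved to a compound with a hydrogen-bond donor. Acid 25 is submitted to the conditions of step 16 without prior desilylation. This gives the silyl-protected cycloadduct (5S,7S,10R,15S)-11,12-dimethoxy-16-(triisopropylsilyloxy)abieta-8,11,13-trien-20,7-olide F1 together with its diastereomer. HF·pyridine then frees the primary alcohol (5S,7S,10R,15S)-16-hydroxy-11,12-dimethoxyabieta-8,11,13-trien-20,7-olide F2. The diastereomers are separated at this stage by chromatography or crystallisation, and F2 is acetylated (Ac2O, pyridine, DMAP) to 29.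

**Step 7.** Palladation of the crowded, electron-rich ring may be sluggish or incomplete, the arene may degrade oxidatively under O2 at 90 °C, or the carboxylate may add back to the new acrylate.

Fallback (sets out from 8, returns at 16): the C8 carbon is brought in by a second directed lithiation instead of C–H palladation. Lithiation of 8 as in step 5 and trapping with dimethylmethyleneiminium iodide gives the benzylamine N,N-dimethyl-1-{2,3-dimethoxy-4-[(2S)-1-(triisopropylsilyloxy)propan-2-yl]phenyl}methanamine F3. The CH2NMe2 group directs a second lithiation (n-BuLi, Et2O) to C8, its only free ortho position, and DMF gives the amino aldehyde 2-[(dimethylamino)methyl]-3,4-dimethoxy-5-[(2S)-1-(triisopropylsilyloxy)propan-2-yl]benzaldehyde F4. Acetalisation (HC(OMe)3, MeOH, TsOH in slight excess over the amine) gives the amino acetal 1-{6-(dimethoxymethyl)-2,3-dimethoxy-4-[(2S)-1-(triisopropylsilyloxy)propan-2-yl]phenyl}-N,N-dimethylmethanamine F5. Ethyl chloroformate cleaves the benzylic C–N bond to the benzylic chloride {(2S)-2-[4-(chloromethyl)-5-(dimethoxymethyl)-2,3-dimethoxyphenyl]propoxy}triisopropylsilane F6. Methoxycarbonylation (CO, MeOH, i-Pr2NEt, catalytic PdCl2(PPh3)2) then gives 16.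

**Step 17.** The acetate may be partly lost to the Lewis acid, demethylation at the hindered C11 may stall at the temperature that protects the acetate, and the free catechol may oxidise on work-up.

Fallback (sets out from 29, returns at 30): the acetate is given up on purpose and put back selectively. Both methyl ethers are cleaved with excess BBr3 (CH2Cl2, −78 → 0 °C) with no attempt to save the acetate. The methanol quench, in which the boron bromides give HBr in methanol, is held at rt until acid-catalysed methanolysis has removed the acetate completely. This gives the triol (5S,7S,10R,15S)-11,12,16-trihydroxyabieta-8,11,13-trien-20,7-olide F7. Only the aliphatic primary hydroxyl is then re-acetylated by transesterification with vinyl acetate catalysed by immobilised lipase B from Candida antarctica, a method that distinguishes primary alcohols from catechol hydroxyls, to give 30.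

**Step 14.** Acyl substitution at the hindered ester, flanked by a doubly ortho-substituted aryl group and the chain, may be incomplete, and forcing conditions may begin to remove the silyl ether.

Fallback (sets out from 23, returns at 24): hydroxide attack at the carbonyl is replaced by SN2 dealkylation at the ester methyl group with LiI in refluxing ethyl acetate. This gives the lithium carboxylate 24 directly, and acidification as in step 14 then gives 25. No new compound is involved.

## Further compounds

```
F1 | step 16 | (5S,7S,10R,15S)-11,12-dimethoxy-16-(triisopropylsilyloxy)abieta-8,11,13-trien-20,7-olide | CC(C)[Si](OC[C@@H](C)c1cc2c(c(OC)c1OC)[C@@]13CCCC(C)(C)[C@@H]1C[C@@H]2OC3=O)(C(C)C)C(C)C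
F2 | step 16 | (5S,7S,10R,15S)-16-hydroxy-11,12-dimethoxyabieta-8,11,13-trien-20,7-olide | OC[C@@H](C)c1cc2c(c(OC)c1OC)[C@@]13CCCC(C)(C)[C@@H]1C[C@@H]2OC3=O
F3 | step 7 | N,N-dimethyl-1-{2,3-dimethoxy-4-[(2S)-1-(triisopropylsilyloxy)propan-2-yl]phenyl}methanamine | CN(C)Cc1ccc([C@H](C)CO[Si](C(C)C)(C(C)C)C(C)C)c(OC)c1OC
F4 | step 7 | 2-[(dimethylamino)methyl]-3,4-dimethoxy-5-[(2S)-1-(triisopropylsilyloxy)propan-2-yl]benzaldehyde | CN(C)Cc1c(C=O)cc([C@H](C)CO[Si](C(C)C)(C(C)C)C(C)C)c(OC)c1OC
F5 | step 7 | 1-{6-(dimethoxymethyl)-2,3-dimethoxy-4-[(2S)-1-(triisopropylsilyloxy)propan-2-yl]phenyl}-N,N-dimethylmethanamine | CN(C)Cc1c(C(OC)OC)cc([C@H](C)CO[Si](C(C)C)(C(C)C)C(C)C)c(OC)c1OC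
F6 | step 7 | {(2S)-2-[4-(chloromethyl)-5-(dimethoxymethyl)-2,3-dimethoxyphenyl]propoxy}triisopropylsilane | ClCc1c(C(OC)OC)cc([C@H](C)CO[Si](C(C)C)(C(C)C)C(C)C)c(OC)c1OC
F7 | step 17 | (5S,7S,10R,15S)-11,12,16-trihydroxyabieta-8,11,13-trien-20,7-olide, (15S)-16-hydroxycarnosol | OC[C@@H](C)c1cc2c(c(O)c1O)[C@@]13CCCC(C)(C)[C@@H]1C[C@@H]2OC3=O
F0 | step 14 | none | none
A1 | alternative 1 | 1-allyl-7,8-dimethoxy-2-(2-methylbut-3-en-2-yl)-6-[(2S)-1-(tert-butyldimethylsilyloxy)propan-2-yl]-1,2-dihydronaphthalene-1-carboxylic acid with C5 and C10 as in the target | CC(C)(C)[Si](C)(C)OC[C@@H](C)c1cc2c(c(OC)c1OC)[C@](CC=C)(C(=O)O)[C@H](C(C)(C)C=C)C=C2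
A2 | alternative 1 | (1S)-4-allyl-5,6-dimethoxy-1-[(1E)-3,3-dimethylpenta-1,4-dien-1-yl]-7-[(2S)-1-(tert-butyldimethylsilyloxy)propan-2-yl]isochroman-3-one (C4 epimers) | CC(C)(C)[Si](C)(C)OC[C@@H](C)c1cc2c(c(OC)c1OC)C(CC=C)C(=O)O[C@H]2/C=C/C(C)(C)C=C
A3 | alternative 2 | benzobicyclo[2.2.2]octadiene cycloadduct with tert-butyldimethylsilyl enol ether bridge, C5, C7 and C10 as in the target | CC(C)(C)[Si](C)(C)OC[C@@H](C)c1cc2c(c(OC)c1OC)[C@@]13CCCC(C)(C)[C@@H]1C[C@@H]2C(O[Si](C)(C)C(C)(C)C)=C3
A4 | alternative 2 | 2-iodo-3,4-dimethoxy-5-[(2S)-1-(tert-butyldimethylsilyloxy)propan-2-yl]phenyl trifluoromethanesulfonate | CC(C)(C)[Si](C)(C)OC[C@@H](C)c1cc(OS(=O)(=O)C(F)(F)F)c(I)c(OC)c1OC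
A5 | alternative 2 | tert-butyldimethylsilyl cross-conjugated dienol ether of (4aS)-5,5-dimethyl-4,4a,5,6,7,8-hexahydronaphthalen-2(3H)-one | CC1(C)CCCC2=CC(O[Si](C)(C)C(C)(C)C)=CC[C@H]21
A6 | alternative 3 | tricyclic enone methyl ester with C3 ketone, C4=C5 alkene and quaternary C10 | CC(C)(C)[Si](C)(C)OC[C@@H](C)c1cc2c(c(OC)c1OC)[C@@]1(C(=O)OC)CCC(=O)C=C1CC2
A7 | alternative 3 | methyl 7,8-dimethoxy-2-oxo-6-[(2S)-1-(tert-butyldimethylsilyloxy)propan-2-yl]-1,2,3,4-tetrahydronaphthalene-1-carboxylate | CC(C)(C)[Si](C)(C)OC[C@@H](C)c1cc2c(c(OC)c1OC)C(C(=O)OC)C(=O)CC2
A8 | alternative 3 | but-3-en-2-one | CC(=O)C=C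
```
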